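**Retrosynthetic overview**

1. Labels: C1 = seven-ring CH bearing 4-hydroxyphenyl; C2 = ring-fusion CH; C3 = five-ring CH bearing 4-hydroxyphenyl; C4 = five-ring CH bearing 3,5-dihydroxyphenyl. Ring A carries the ketone and C1 on two neighbouring carbons; ring D is bonded to C2 at D1, to the ketone at D2 and to C4 at D6, with oxygens at D3 and D5.
2. Feature: in the five-membered ring C2–C3–C4–D6–D1 the neighbours C3 and C4 are both benzylic, and C4 sits on D6, ortho and para to the ring-D oxygens. A nitrogen placed between C3 and C4 makes this ring a 1,3-diaryl-tetrahydroisoquinoline that a Pictet–Spengler closure at D6 delivers, so the C3–C4 bond is made by loss of N2 from that amine.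
3. Disconnections, backwards: aryl ethers; ketone–D2 bond (Friedel–Crafts acylation, seven-membered ring); ring-A carboxyl from an aryl bromide; bond from C1 to ring A (Friedel–Crafts alkylation by the C1 carbinol grown from the C2 ester); C3–C4 (N2 extrusion); C4–D6 and C4–N (Pictet–Spengler); C2–C3 (Mannich addition to an N-tert-butanesulfinyl imine).
4. Ring order: six-membered nitrogen ring, then its contraction to the five-membered ring, then the seven-membered ring.
5. The aryl group on C4 is carried as its bis(4-methylbenzenesulfonate) until C1 is arylated. It stands cis to C1 on the five-membered ring, and as a dimethyl ether it would capture the C1 cation in a six-membered closure.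

Key step: step 6

Remark: carbinol 20 is used as the mixture of both configurations at the carbinol carbon, because this carbon becomes the planar cation 22 in step 9.

**Route**

Step 1
Reactants: 1 4-methoxybenzaldehyde; 2 (S)-2-methylpropane-2-sulfinamide
Product: 3 (S,E)-N-(4-methoxybenzylidene)-2-methylpropane-2-sulfinamide
Conditions: Ti(OEt)4 (2 equiv), THF, rt
Reagents that add atoms: none
Why: Condensation of an aldehyde with tert-butanesulfinamide, with Ti(OEt)4 as Lewis acid and water scavenger, should give the E sulfinyl imine without touching the sulfur stereocentre.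

Step 2
Reactants: 4 methyl 2-(3,5-dimethoxyphenyl)acetate; 3 (S,E)-N-(4-methoxybenzylidene)-2-methylpropane-2-sulfinamide
Product: 7 methyl (2R,3R)-3-{[(S)-tert-butylsulfinyl]amino}-2-(3,5-dimethoxyphenyl)-3-(4-methoxyphenyl)propanoate, via lithium enolate 5 (not isolated), via titanium enolate 6 (not isolated)
Conditions: LiN(i-Pr)2, THF, −78 °C; ClTi(Oi-Pr)3; then 3, −78 °C; aq. NH4Cl
Reagents that add atoms: none
Why: Mannich-type addition of a titanium ester enolate to an N-tert-butanesulfinyl aldimine through a closed six-membered chair transition state in which titanium binds the imine nitrogen and the sulfinyl oxygen; the (S)-sulfinyl group should direct the enolate to the imine face that gives 3R, and the enolate with aryl trans to O–Ti, meeting the E imine whose aryl group is axial, should give the syn (2R,3R) relation (C2–C3 bond).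

Step 3
Reactants: 7 methyl (2R,3R)-3-{[(S)-tert-butylsulfinyl]amino}-2-(3,5-dimethoxyphenyl)-3-(4-methoxyphenyl)propanoate
Product: 8 methyl (2R,3R)-3-amino-2-(3,5-dimethoxyphenyl)-3-(4-methoxyphenyl)propanoate
Conditions: HCl (4 M in dioxane), MeOH, 0 °C → rt; then aq. NaHCO3
Reagents that add atoms: none
Why: Acidic methanolysis of the S–N bond is the standard removal of the tert-butanesulfinyl group and leaves both carbon stereocentres untouched.

Step 4
Reactants: 9 3,5-dihydroxybenzaldehyde
Product: 10 3,5-bis(tosyloxy)benzaldehyde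
Conditions: TsCl (2.2 equiv), Et3N, DMAP (cat.), CH2Cl2, 0 °C → rt
Reagents that add atoms: 4-methylbenzenesulfonyl chloride (Cc1ccc(cc1)S(Cl)(=O)=O)
Why: Base-mediated O-sulfonylation of both phenols should give an aldehyde whose ring is too electron-poor for Friedel–Crafts chemistry and whose sulfonates come off with hydroxide in step 11.

Step 5
Reactants: 8 methyl (2R,3R)-3-amino-2-(3,5-dimethoxyphenyl)-3-(4-methoxyphenyl)propanoate; 10 3,5-bis(tosyloxy)benzaldehyde
Product: 12 methyl (1S,3R,4R)-1-[3,5-bis(tosyloxy)phenyl]-6,8-dimethoxy-3-(4-methoxyphenyl)-1,2,3,4-tetrahydroisoquinoline-4-carboxylate, via imine 11 (not isolated)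
Conditions: 4 Å molecular sieves, CH2Cl2, rt; then CF3CO2H, 0 °C → rt; aq. NaHCO3
Reagents that add atoms: none
Why: Pictet–Spengler reaction: protonated imine 11 is attacked by ring D through D6 (6-endo-trig; D2 and D6 are equivalent before closure and both are ortho and para to methoxy groups), and the new aryl group at C4 should take the pseudoaxial position away from the peri methoxy group at D5, which gives the 1,3-trans amine.

Step 6
Reactants: 12 methyl (1S,3R,4R)-1-[3,5-bis(tosyloxy)phenyl]-6,8-dimethoxy-3-(4-methoxyphenyl)-1,2,3,4-tetrahydroisoquinoline-4-carboxylate; 13 N-(benzyloxy)-N-(pivaloyloxy)-4-(trifluoromethyl)benzamide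
Product: 17 methyl (1S,2R,3S)-3-[3,5-bis(tosyloxy)phenyl]-4,6-dimethoxy-2-(4-methoxyphenyl)-2,3-dihydro-1H-indene-1-carboxylate, via hydrazide 14 (not isolated), via isodiazene 15 (not isolated), via diradical 16 (not isolated)
Conditions: 13 (1.5 equiv), THF, 45 °C
Reagents that add atoms: none
Why: The only N–H attacks the nitrogen of the anomeric amide with loss of pivalate to give hydrazide 14, whose benzyloxy group shifts to the acyl carbon and releases benzyl 4-(trifluoromethyl)benzoate and isodiazene 15; 15 loses N2 and leaves the benzylic radical centres C3 and C4 of diradical 16, which combine to the C3–C4 bond. The closest known reaction is the nitrogen deletion of secondary amines by anomeric amides, which contracts tetrahydroisoquinolines to indanes. The five-membered ring C2–C3–C4–D6–D1 closes by combination of the two ends of a 1,5-diradical held together by ring D and C2, that is a contraction of the six-membered amine by one atom and not a polar cyclisation. C2 is no radical centre and keeps its configuration; C3 should form with its 4-methoxyphenyl group trans to the ester on C2 and C4 with its aryl group trans to the aryl group on C3, because this keeps the three substituents apart in the closing envelope, and collapse with retention from the 1,3-trans amine 12 leads to the same isomer; this diastereocontrol is untested. The step needs recombination to outrun hydrogen transfer between the radical centres (a ring-opened stilbene ester) and rotation to a cis arrangement; the short tether and the benzylic stabilisation of both centres should secure this, and the aryl sulfonates, the ester and the methyl ethers are inert to the reagent.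

Step 7
Reactants: 17 methyl (1S,2R,3S)-3-[3,5-bis(tosyloxy)phenyl]-4,6-dimethoxy-2-(4-methoxyphenyl)-2,3-dihydro-1H-indene-1-carboxylate
Product: 18 (1S,2R,3S)-3-[3,5-bis(tosyloxy)phenyl]-4,6-dimethoxy-2-(4-methoxyphenyl)-2,3-dihydro-1H-indene-1-carbaldehyde
Conditions: i-Bu2AlH (1.2 equiv), CH2Cl2, −78 °C; MeOH, then aq. potassium sodium tartrate
Reagents that add atoms: none
Why: Partial reduction of a methyl ester by i-Bu2AlH, whose aluminium hemiacetal is stable at −78 °C and gives the aldehyde on work-up; the centre next to the aldehyde can epimerise, but the trans arrangement drawn is the more stable one.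

Step 8
Reactants: 18 (1S,2R,3S)-3-[3,5-bis(tosyloxy)phenyl]-4,6-dimethoxy-2-(4-methoxyphenyl)-2,3-dihydro-1H-indene-1-carbaldehyde; 19 4-methoxyphenylmagnesium bromide
Product: 20 [(1S,2R,3S)-3-[3,5-bis(tosyloxy)phenyl]-4,6-dimethoxy-2-(4-methoxyphenyl)-2,3-dihydro-1H-inden-1-yl](4-methoxyphenyl)methanol (both carbinol epimers)
Conditions: 19 (1.5 equiv), THF, −78 → 0 °C; aq. NH4Cl
Reagents that add atoms: none
Why: Grignard addition to the aldehyde is much faster at low temperature than attack on the aryl sulfonates, and the configuration of the new carbinol carbon (C1) need not be controlled because it is ionised in step 9.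

Step 9
Reactants: 20 [(1S,2R,3S)-3-[3,5-bis(tosyloxy)phenyl]-4,6-dimethoxy-2-(4-methoxyphenyl)-2,3-dihydro-1H-inden-1-yl](4-methoxyphenyl)methanol; 21 1-bromo-3,5-dimethoxybenzene
Product: 23 (1R,2S,3S)-1-[(S)-(2-bromo-4,6-dimethoxyphenyl)(4-methoxyphenyl)methyl]-3-[3,5-bis(tosyloxy)phenyl]-4,6-dimethoxy-2-(4-methoxyphenyl)-2,3-dihydro-1H-indene, via benzylic cation 22 (not isolated)
Conditions: 21 (20 equiv), CF3SO3H (10 mol%), (CF3)2CHOH/CH2Cl2, −20 → 0 °C
Reagents that add atoms: none
Why: Friedel–Crafts benzylation: the acid ionises the 4-methoxybenzylic carbinol to cation 22, and the bromoarene should react at the position ortho to bromine and para to methoxy (the site its formylation takes) to form the bond from C1 to ring A; the bis-sulfonate ring on C4 is too electron-poor to close onto C1, and the arene should add to the cation face turned to flat ring D, because the other face is screened by C3 and by the C4 aryl group on the same side of the five-membered ring, which sets C1 as S.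

Step 10
Reactants: 23 (1R,2S,3S)-1-[(S)-(2-bromo-4,6-dimethoxyphenyl)(4-methoxyphenyl)methyl]-3-[3,5-bis(tosyloxy)phenyl]-4,6-dimethoxy-2-(4-methoxyphenyl)-2,3-dihydro-1H-indene
Product: 24 methyl 2-{(S)-[(1R,2S,3S)-3-[3,5-bis(tosyloxy)phenyl]-4,6-dimethoxy-2-(4-methoxyphenyl)-2,3-dihydro-1H-inden-1-yl](4-methoxyphenyl)methyl}-3,5-dimethoxybenzoate
Conditions: Pd(OAc)2 (5 mol%), Xantphos (10 mol%), CO (1 atm), Et3N, MeOH/toluene, 80 °C
Reagents that add atoms: carbon monoxide ([C-]#[O+]); methanol (CO)
Why: Palladium-catalysed alkoxycarbonylation of an aryl bromide (zerovalent palladium inserts into C–Br, CO inserts, methanol cleaves the acyl complex) puts the carboxyl carbon on the ring-A carbon next to the one bonded to C1, and aryl sulfonates do not add to this catalyst under these conditions.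

Step 11
Reactants: 24 methyl 2-{(S)-[(1R,2S,3S)-3-[3,5-bis(tosyloxy)phenyl]-4,6-dimethoxy-2-(4-methoxyphenyl)-2,3-dihydro-1H-inden-1-yl](4-methoxyphenyl)methyl}-3,5-dimethoxybenzoate
Product: 25 2-{(S)-[(1R,2S,3S)-3-(3,5-dihydroxyphenyl)-4,6-dimethoxy-2-(4-methoxyphenyl)-2,3-dihydro-1H-inden-1-yl](4-methoxyphenyl)methyl}-3,5-dimethoxybenzoic acid
Conditions: KOH (excess), EtOH/H2O, 85 °C; then aq. HCl to pH 3
Reagents that add atoms: potassium hydroxide ([K+].[OH-])
Why: Saponification of the hindered benzoate and hydroxide cleavage of both aryl sulfonates at sulfur should occur in one operation, and no base-labile stereocentre is present because the ketone is not yet formed.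

Step 12
Reactants: 25 2-{(S)-[(1R,2S,3S)-3-(3,5-dihydroxyphenyl)-4,6-dimethoxy-2-(4-methoxyphenyl)-2,3-dihydro-1H-inden-1-yl](4-methoxyphenyl)methyl}-3,5-dimethoxybenzoic acid
Product: 28 hexa-O-methyl ether of the target (3,5-dihydroxyphenyl on C4 free), via mixed anhydride 26 (not isolated), via ketone bis(trifluoroacetate) 27 (not isolated)
Conditions: (CF3CO)2O (6 equiv), CF3CO2H, CH2Cl2, 0 → 40 °C; then aq. NaHCO3
Reagents that add atoms: none
Why: Intramolecular Friedel–Crafts acylation: the anhydride turns the acid into its mixed trifluoroacetic anhydride and the two phenols into unreactive trifluoroacetates, and the acyl group attacks D2, the only position within reach that is ortho and para to methoxy groups, to close the seven-membered ring before bicarbonate frees the phenols again.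

Step 13
Reactants: 28 hexa-O-methyl ether of the target (3,5-dihydroxyphenyl on C4 free)
Product: 29 CNP0116600.1 (target; C1 S, C2 R, C3 S, C4 S)
Conditions: BBr3 (15 equiv), CH2Cl2, −78 °C → rt; then H2O
Reagents that add atoms: none
Why: Lewis-acid cleavage of all six aryl methyl ethers by BBr3 is standard for this class of polyphenol ethers, and the benzylic methines and the diaryl ketone are not affected.

**Compound list**

1 | 4-methoxybenzaldehyde | COc1ccc(C=O)cc1 | starting material
2 | (S)-2-methylpropane-2-sulfinamide | CC(C)(C)[S@](=O)N | starting material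
3 | (S,E)-N-(4-methoxybenzylidene)-2-methylpropane-2-sulfinamide | COc1ccc(/C=N/[S@@](=O)C(C)(C)C)cc1 | intermediate
4 | methyl 2-(3,5-dimethoxyphenyl)acetate | COC(=O)Cc1cc(OC)cc(OC)c1 | starting material
5 | lithium enolate of 4 (aryl trans to O–Li) | [Li]O/C(OC)=C/c1cc(OC)cc(OC)c1 | intermediate
6 | tri(isopropoxy)titanium enolate of 4 (aryl trans to O–Ti) | CC(C)O[Ti](OC(C)C)(OC(C)C)O/C(OC)=C/c1cc(OC)cc(OC)c1 | intermediate
7 | methyl (2R,3R)-3-{[(S)-tert-butylsulfinyl]amino}-2-(3,5-dimethoxyphenyl)-3-(4-methoxyphenyl)propanoate | COC(=O)[C@H](c1cc(OC)cc(OC)c1)[C@@H](N[S@@](=O)C(C)(C)C)c1ccc(OC)cc1 | intermediate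
8 | methyl (2R,3R)-3-amino-2-(3,5-dimethoxyphenyl)-3-(4-methoxyphenyl)propanoate | COC(=O)[C@H](c1cc(OC)cc(OC)c1)[C@@H](N)c1ccc(OC)cc1 | intermediate
9 | 3,5-dihydroxybenzaldehyde | O=Cc1cc(O)cc(O)c1 | starting material
10 | 3,5-bis(tosyloxy)benzaldehyde | Cc1ccc(cc1)S(=O)(=O)Oc1cc(C=O)cc(OS(=O)(=O)c2ccc(C)cc2)c1 | intermediate
11 | E imine of amine 8 and aldehyde 10 | COC(=O)[C@H](c1cc(OC)cc(OC)c1)[C@@H](/N=C/c1cc(OS(=O)(=O)c2ccc(C)cc2)cc(OS(=O)(=O)c2ccc(C)cc2)c1)c1ccc(OC)cc1 | intermediate
12 | methyl (1S,3R,4R)-1-[3,5-bis(tosyloxy)phenyl]-6,8-dimethoxy-3-(4-methoxyphenyl)-1,2,3,4-tetrahydroisoquinoline-4-carboxylate | COC(=O)[C@@H]1c2cc(OC)cc(OC)c2[C@H](c2cc(OS(=O)(=O)c3ccc(C)cc3)cc(OS(=O)(=O)c3ccc(C)cc3)c2)N[C@H]1c1ccc(OC)cc1 | intermediate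
13 | N-(benzyloxy)-N-(pivaloyloxy)-4-(trifluoromethyl)benzamide | CC(C)(C)C(=O)ON(OCc1ccccc1)C(=O)c1ccc(cc1)C(F)(F)F | starting material
14 | N-amination adduct of 12: ring nitrogen bonded to N(OBn)C(=O)C6H4CF3 | COC(=O)[C@@H]1c2cc(OC)cc(OC)c2[C@H](c2cc(OS(=O)(=O)c3ccc(C)cc3)cc(OS(=O)(=O)c3ccc(C)cc3)c2)N(N(OCc2ccccc2)C(=O)c2ccc(cc2)C(F)(F)F)[C@H]1c1ccc(OC)cc1 | intermediate
15 | isodiazene (1,1-diazene) of 12 | COC(=O)[C@@H]1c2cc(OC)cc(OC)c2[C@H](c2cc(OS(=O)(=O)c3ccc(C)cc3)cc(OS(=O)(=O)c3ccc(C)cc3)c2)[N+](=[N-])[C@H]1c1ccc(OC)cc1 | intermediate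
16 | 1,5-diradical with radical centres at C3 and C4 | COC(=O)[C@@H]([CH]c1ccc(OC)cc1)c1cc(OC)cc(OC)c1[CH]c1cc(OS(=O)(=O)c2ccc(C)cc2)cc(OS(=O)(=O)c2ccc(C)cc2)c1 | intermediate
17 | methyl (1S,2R,3S)-3-[3,5-bis(tosyloxy)phenyl]-4,6-dimethoxy-2-(4-methoxyphenyl)-2,3-dihydro-1H-indene-1-carboxylate | COC(=O)[C@@H]1c2cc(OC)cc(OC)c2[C@H](c2cc(OS(=O)(=O)c3ccc(C)cc3)cc(OS(=O)(=O)c3ccc(C)cc3)c2)[C@H]1c1ccc(OC)cc1 | intermediate
18 | (1S,2R,3S)-3-[3,5-bis(tosyloxy)phenyl]-4,6-dimethoxy-2-(4-methoxyphenyl)-2,3-dihydro-1H-indene-1-carbaldehyde | O=C[C@@H]1c2cc(OC)cc(OC)c2[C@H](c2cc(OS(=O)(=O)c3ccc(C)cc3)cc(OS(=O)(=O)c3ccc(C)cc3)c2)[C@H]1c1ccc(OC)cc1 | intermediate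
19 | 4-methoxyphenylmagnesium bromide | COc1ccc([Mg]Br)cc1 | starting material
20 | [(1S,2R,3S)-3-[3,5-bis(tosyloxy)phenyl]-4,6-dimethoxy-2-(4-methoxyphenyl)-2,3-dihydro-1H-inden-1-yl](4-methoxyphenyl)methanol, both carbinol epimers | COc1ccc(cc1)C(O)[C@@H]1c2cc(OC)cc(OC)c2[C@H](c2cc(OS(=O)(=O)c3ccc(C)cc3)cc(OS(=O)(=O)c3ccc(C)cc3)c2)[C@H]1c1ccc(OC)cc1 | intermediate
21 | 1-bromo-3,5-dimethoxybenzene | COc1cc(Br)cc(OC)c1 | starting material
22 | 4-methoxybenzylic cation at C1 derived from 20 | COc1ccc(cc1)[CH+][C@@H]1c2cc(OC)cc(OC)c2[C@H](c2cc(OS(=O)(=O)c3ccc(C)cc3)cc(OS(=O)(=O)c3ccc(C)cc3)c2)[C@H]1c1ccc(OC)cc1 | intermediate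
23 | (1R,2S,3S)-1-[(S)-(2-bromo-4,6-dimethoxyphenyl)(4-methoxyphenyl)methyl]-3-[3,5-bis(tosyloxy)phenyl]-4,6-dimethoxy-2-(4-methoxyphenyl)-2,3-dihydro-1H-indene | COc1cc(Br)c(c(OC)c1)[C@H](c1ccc(OC)cc1)[C@@H]1c2cc(OC)cc(OC)c2[C@H](c2cc(OS(=O)(=O)c3ccc(C)cc3)cc(OS(=O)(=O)c3ccc(C)cc3)c2)[C@H]1c1ccc(OC)cc1 | intermediate
24 | methyl 2-{(S)-[(1R,2S,3S)-3-[3,5-bis(tosyloxy)phenyl]-4,6-dimethoxy-2-(4-methoxyphenyl)-2,3-dihydro-1H-inden-1-yl](4-methoxyphenyl)methyl}-3,5-dimethoxybenzoate | COC(=O)c1cc(OC)cc(OC)c1[C@H](c1ccc(OC)cc1)[C@@H]1c2cc(OC)cc(OC)c2[C@H](c2cc(OS(=O)(=O)c3ccc(C)cc3)cc(OS(=O)(=O)c3ccc(C)cc3)c2)[C@H]1c1ccc(OC)cc1 | intermediate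
25 | 2-{(S)-[(1R,2S,3S)-3-(3,5-dihydroxyphenyl)-4,6-dimethoxy-2-(4-methoxyphenyl)-2,3-dihydro-1H-inden-1-yl](4-methoxyphenyl)methyl}-3,5-dimethoxybenzoic acid | OC(=O)c1cc(OC)cc(OC)c1[C@H](c1ccc(OC)cc1)[C@@H]1c2cc(OC)cc(OC)c2[C@H](c2cc(O)cc(O)c2)[C@H]1c1ccc(OC)cc1 | intermediate
26 | mixed trifluoroacetic anhydride of 25 with both phenols as trifluoroacetates | FC(F)(F)C(=O)OC(=O)c1cc(OC)cc(OC)c1[C@H](c1ccc(OC)cc1)[C@@H]1c2cc(OC)cc(OC)c2[C@H](c2cc(OC(=O)C(F)(F)F)cc(OC(=O)C(F)(F)F)c2)[C@H]1c1ccc(OC)cc1 | intermediate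
27 | seven-ring ketone with both phenols on the C4 aryl group as trifluoroacetates | O=C1c2cc(OC)cc(OC)c2[C@H](c2ccc(OC)cc2)[C@@H]2c3c1c(OC)cc(OC)c3[C@H](c1cc(OC(=O)C(F)(F)F)cc(OC(=O)C(F)(F)F)c1)[C@H]2c1ccc(OC)cc1 | intermediate
28 | hexa-O-methyl ether of the target: methyl ethers on rings A and D and on both 4-oxyphenyl groups, free 3,5-dihydroxyphenyl on C4 (C1 S, C2 R, C3 S, C4 S) | O=C1c2cc(OC)cc(OC)c2[C@H](c2ccc(OC)cc2)[C@@H]2c3c1c(OC)cc(OC)c3[C@H](c1cc(O)cc(O)c1)[C@H]2c1ccc(OC)cc1 | intermediate
29 | CNP0116600.1 (C1 S, C2 R, C3 S, C4 S) | O=C1c2cc(O)cc(O)c2[C@H](c2ccc(O)cc2)[C@@H]2c3c1c(O)cc(O)c3[C@H](c1cc(O)cc(O)c1)[C@H]2c1ccc(O)cc1 | target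

**Step count**

Total: 13 steps. Longest linear sequence: 12 steps (steps 1, 2, 3 and 5 to 13, from 4-methoxybenzaldehyde); step 4 is a one-step side branch.

**Steps most likely to fail**

Step 6 (key step). Amination of the nitrogen, which carries a branched benzylic carbon on each side, may be slower than decomposition of the reagent. The diradical may also transfer hydrogen between its centres to give a ring-opened stilbene ester, or rotate before collapse to give the C3/C4 cis indane. The fallback sets out from 12 and comes back at 17. It makes the same isodiazene stepwise by known chemistry, with N2 lost at lower temperature. Nitrosation of 12 with tert-butyl nitrite in THF should give the N-nitrosamine F1, since the nitrosyl transfer is little affected by hindrance. Reduction with Zn in AcOH should give the N-amino compound F2. Oxidation of F2 with HgO in CH2Cl2/EtOH at −20 °C → rt should give isodiazene 15, which loses N2 and closes to 17. Oxidation of 1,1-disubstituted hydrazines that carry two benzylic carbons is a known way to couple the two carbons with loss of N2, and in cyclic cases it tends to retain configuration.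

Step 9. The arene may add to the other face of cation 22 and give the C1 epimer. The bromoarene may react at the position between its two methoxy groups. The cation may lose the proton at C2 reversibly, which erodes the C2 configuration. Ring D of a second molecule may be alkylated. The fallback sets out from 18 and 21 and comes back at 23. It introduces the two aryl groups on C1 in the reverse order, so that the bond to ring A is made by a defined organometallic and the cation meets a simple arene. Iodination of 21 with N-iodosuccinimide in MeCN should give 1-bromo-2-iodo-3,5-dimethoxybenzene F3. Iodine–magnesium exchange with i-PrMgCl·LiCl in THF at −40 °C should give (2-bromo-4,6-dimethoxyphenyl)magnesium chloride F4. Addition of F4 to aldehyde 18 should give the ring-A carbinol F5. Ionisation of F5 with catalytic CF3SO3H in anisole/(CF3)2CHOH should bring in the 4-methoxyphenyl group through the para position of anisole and give 23. Because the two aryl groups have changed roles, an arene entering from the face that gave the wrong epimer in step 9 now gives the right one.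

Step 2. The syn/anti ratio may be poor, because the enolate geometry of an arylacetate is less certain than that of simple esters. This would misplace C2, the one centre that passes the key step unchanged. The fallback sets out from 3 and 4 and comes back at 12. It sets C2 by equilibration in the ring instead of in the C–C bond formation. If the addition gives mainly the anti adduct, methyl (2S,3R)-3-{[(S)-tert-butylsulfinyl]amino}-2-(3,5-dimethoxyphenyl)-3-(4-methoxyphenyl)propanoate F6, this is carried on. HCl in MeOH should give the anti amino ester F7, and the Pictet–Spengler closure with 10 under the conditions of step 5 should give the 3,4-cis tetrahydroisoquinoline F8. The non-nucleophilic base DBU in toluene at 60 °C should then epimerise the ester-bearing benzylic carbon C2 to the more stable 3,4-trans isomer 12 without attacking the aryl sulfonates.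

**Further compounds**

F1 | step 6 | methyl (1S,3R,4R)-1-[3,5-bis(tosyloxy)phenyl]-6,8-dimethoxy-3-(4-methoxyphenyl)-2-nitroso-1,2,3,4-tetrahydroisoquinoline-4-carboxylate | COC(=O)[C@@H]1c2cc(OC)cc(OC)c2[C@H](c2cc(OS(=O)(=O)c3ccc(C)cc3)cc(OS(=O)(=O)c3ccc(C)cc3)c2)N(N=O)[C@H]1c1ccc(OC)cc1
F2 | step 6 | methyl (1S,3R,4R)-2-amino-1-[3,5-bis(tosyloxy)phenyl]-6,8-dimethoxy-3-(4-methoxyphenyl)-1,2,3,4-tetrahydroisoquinoline-4-carboxylate | COC(=O)[C@@H]1c2cc(OC)cc(OC)c2[C@H](c2cc(OS(=O)(=O)c3ccc(C)cc3)cc(OS(=O)(=O)c3ccc(C)cc3)c2)N(N)[C@H]1c1ccc(OC)cc1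
F3 | step 9 | 1-bromo-2-iodo-3,5-dimethoxybenzene | COc1cc(Br)c(I)c(OC)c1
F4 | step 9 | (2-bromo-4,6-dimethoxyphenyl)magnesium chloride | COc1cc(Br)c([Mg]Cl)c(OC)c1
F5 | step 9 | (2-bromo-4,6-dimethoxyphenyl)[(1S,2R,3S)-3-[3,5-bis(tosyloxy)phenyl]-4,6-dimethoxy-2-(4-methoxyphenyl)-2,3-dihydro-1H-inden-1-yl]methanol, both carbinol epimers | COc1cc(Br)c(c(OC)c1)C(O)[C@@H]1c2cc(OC)cc(OC)c2[C@H](c2cc(OS(=O)(=O)c3ccc(C)cc3)cc(OS(=O)(=O)c3ccc(C)cc3)c2)[C@H]1c1ccc(OC)cc1
F6 | step 2 | methyl (2S,3R)-3-{[(S)-tert-butylsulfinyl]amino}-2-(3,5-dimethoxyphenyl)-3-(4-methoxyphenyl)propanoate | COC(=O)[C@@H](c1cc(OC)cc(OC)c1)[C@@H](N[S@@](=O)C(C)(C)C)c1ccc(OC)cc1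
F7 | step 2 | methyl (2S,3R)-3-amino-2-(3,5-dimethoxyphenyl)-3-(4-methoxyphenyl)propanoate | COC(=O)[C@@H](c1cc(OC)cc(OC)c1)[C@@H](N)c1ccc(OC)cc1
F8 | step 2 | methyl (1S,3R,4S)-1-[3,5-bis(tosyloxy)phenyl]-6,8-dimethoxy-3-(4-methoxyphenyl)-1,2,3,4-tetrahydroisoquinoline-4-carboxylate | COC(=O)[C@H]1c2cc(OC)cc(OC)c2[C@H](c2cc(OS(=O)(=O)c3ccc(C)cc3)cc(OS(=O)(=O)c3ccc(C)cc3)c2)N[C@H]1c1ccc(OC)cc1
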